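Five flasks hold the partner at one charge and step up the starting material, and we want the target in each at the set time.

| setting | autumn | winter | zeta | epsilon | eta | beta | delta |
|---|---|---|---|---|---|---|---|
| starting material | 0.053 M | 1.3 M | 0.080 M | 0.15 M | 0.30 M | 0.60 M | 1.5 M |
| partner | 0.425 M | 0.425 M | 0.425 M | 0.425 M | 0.425 M | 0.425 M | 0.425 M |
| remark | run made earlier | run made earlier |  |  |  |  |  |
| time |  |  | 40 min | 40 min | 40 min | 40 min | 40 min |

| run | time / min | target / % | starting material / % |
|---|---|---|---|
| autumn | 1.00 | 0 | 97 |
| autumn | 3.00 | 5 | 90 |
| autumn | 6.00 | 14 | 84 |
| autumn | 8.00 | 11 | 83 |
| autumn | 12.0 | 22 | 75 |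
| autumn | 15.0 | 19 | 67 |
| autumn | 20.0 | 28 | 58 |
| winter | 1.00 | 0 | 96 |
| winter | 3.00 | 3 | 89 |
| winter | 6.00 | 4 | 82 |
| winter | 8.00 | 5 | 76 |
| winter | 12.0 | 1 | 65 |
| winter | 15.0 | 4 | 66 |
| winter | 20.0 | 0 | 55 |

(scatter of a reading: 2 percentage points)

- "hardly changes" means that all values lie within two and a half points (for a concentration: within two and a half percent of the largest)

* [target] at the end for zeta, epsilon, eta, beta, delta, in this order
* the course of these numbers from the first flask to the last (falls, then rises / falls all the way / hardly changes / rises, then falls / rises all the way)

The winter run charged 24.5 times the starting material of the autumn run. As a concentration, its target averages 0.0368 M from the second reading on, give or take 0.0106 M. The autumn run reaches 0.0148 M at its last reading, which is less than that winter level.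

We assume that the starting material both makes target and destroys it. Both rates then scale with the starting material, so at a fixed partner level the balance falls at one target level however much starting material stands. We read the winter average as that level and call it the ceiling: the target concentration at which target is used up as fast as it is made, the quasi-steady state of an intermediate. So we expect the row to climb at first and then stay at or under the ceiling.

The forecast gives 0.031 M, 0.043 M, 0.055 M, 0.064 M and 0.072 M, a row that rises all the way, and it grants that under such destruction “the high end would plateau or sag”. From its second value on, it stands above our ceiling.

The flasks give 0.0217 M, 0.0271 M, 0.0267 M, 0.0187 M and 0.00623 M: the row rises, then falls, turning at 0.21 M of starting material.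

    starting material + partner → target, rate k1*[starting material]*[partner]^1.5 (k = 0.0685 /M^1.5/min)
    starting material ⇌ dormant form (K = 0.220, k = 0.00811 /min)
    starting material + target → side product (k = 0.502 /M/min)

Set the making and using of target equal in this scheme and the starting material cancels, which leaves the ceiling following the partner's factor in the first step. Zeta keeps 92% of its partner at the end, which lowers our ceiling to 0.0325 M. Divided by the target of zeta, that gives 1.50, and at the end target in zeta is made 1.53 times faster than it is destroyed, each step taken net. Delta keeps 29% of its partner, so our ceiling, read from the winter run, comes to 0.00562 M in delta, beside 0.00623 M of target.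

The earlier runs and the new flask are calculated on assumed constants; the scatter is artificial.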